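The chroman is disconnected at C2–C3 and O1–C2. This exposes the quaternary C2, with its methyl group and the C1′ chain, as the carbonyl carbon of geranylacetone, and C3, C4 and the arene (C4a–C8a) as an o-hydroxyacetophenone. In one operation a chiral primary amine joins the two ketones (C2–C3) and lets the C8a phenol close the pyranone ring onto C2, which gives the whole carbon skeleton and the only stereocentre. The precursor is 2,5-dihydroxy-3-methylacetophenone carried as its 5-O-triisopropylsilyl ether, so that a single free phenol meets the catalyst; removal of the C4 oxygen and oxidation of the terminal (E)-methyl group follow.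

Key step: step 4

Remark: the sense of induction of the amine catalyst in step 4 cannot be derived from precedent. The quinine-derived catalyst is written, and its quinidine-derived pseudoenantiomer takes its place if the first favours the (2S) series.

Remark: 7 is expected as interconverting (2E)/(2Z) isomers (the 2E form is drawn) and 9 as a mixture of C4 epimers; neither affects the outcome.

**Step 1**
Reactants: 1 4-methoxy-2-methylphenol
Product: 3 1-(2-hydroxy-5-methoxy-3-methylphenyl)ethanone, via 4-methoxy-2-methylphenyl acetate 2 (not isolated)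
Conditions: Ac2O (1.1 equiv), BF3·OEt2 (excess, neat), rt then 90 °C; aq. NaOAc work-up
Reagents that add atoms: acetic anhydride, CC(=O)OC(C)=O
Why: O-Acetylation is followed in the same pot by a BF3-promoted Fries rearrangement, and the acetyl group can only arrive at C6 because the other ortho position carries the methyl group and the para position the methoxy group.

**Step 2**
Reactants: 3 1-(2-hydroxy-5-methoxy-3-methylphenyl)ethanone
Product: 4 1-(2,5-dihydroxy-3-methylphenyl)ethanone
Conditions: BBr3 (2.5 equiv), CH2Cl2, −78 °C → rt; H2O
Reagents that add atoms: none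
Why: BBr3 cleaves the aryl methyl ether (Lewis-acid O-demethylation) and leaves the chelated aryl ketone untouched, a standard transformation on methoxyacetophenones.

**Step 3**
Reactants: 4 1-(2,5-dihydroxy-3-methylphenyl)ethanone
Product: 5 1-{2-hydroxy-3-methyl-5-[(triisopropylsilyl)oxy]phenyl}ethanone
Conditions: TIPSCl (1.05 equiv), imidazole (2 equiv), DMF, 0 °C → rt
Reagents that add atoms: chlorotriisopropylsilane, CC(C)[Si](Cl)(C(C)C)C(C)C
Why: Silyl ether formation goes to the unhindered C5 hydroxyl because the C2 hydroxyl is hydrogen-bonded to the acetyl group and flanked by the C3 methyl group, and the bulky TIPS ether should survive amines, hydride and the later oxidations.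

**Step 4**
Reactants: 5 1-{2-hydroxy-3-methyl-5-[(triisopropylsilyl)oxy]phenyl}ethanone; 6 (5E)-6,10-dimethylundeca-5,9-dien-2-one (geranylacetone, 1.5 equiv)
Product: 8 (2R)-2-[(3E)-4,8-dimethylnona-3,7-dien-1-yl]-2,8-dimethyl-6-[(triisopropylsilyl)oxy]-2,3-dihydro-4H-chromen-4-one, via open-chain aryl trienone 7 (not isolated)
Conditions: 9-amino-9-deoxy-epi-quinine (20 mol %), PhCO2H (40 mol %), 4 Å MS, toluene, 40 °C; stopped at full conversion and taken directly into step 5
Reagents that add atoms: none
Why: Proposed new method: the primary amine of the cinchona catalyst condenses with geranylacetone to a ketiminium ion, the enol of the o-hydroxyacetophenone adds to it (Mannich-type, forming C2–C3), and β-elimination of the amine releases enone 7, whose E and Z forms interconvert through the catalyst-bound dienamine. The same amine then activates 7 as its iminium ion while the quinuclidine nitrogen, acting as general base, delivers the C8a phenol to C2 (O1–C2), closing the pyranone ring by a 6-endo-trig oxa-Michael addition; hydrolysis of the resulting enamine frees 8 and the catalyst. The closest known reactions are the racemic pyrrolidine-mediated Kabbe chromanone synthesis from o-hydroxyacetophenones and ketones, and the organocatalytic asymmetric oxa-Michael cyclisations that give 2-monosubstituted chromanones; an enantioselective closure onto a β,β-disubstituted enone generated in the flask from two ketones has not been shown. The C2 stereocentre is set under catalyst control in the C–O bond-forming step, the ion pair of protonated quinuclidine and phenoxide held next to the iminium exposing one face of the β-carbon, and the (2R) sense is secured by the choice of pseudoenantiomeric catalyst. The step needs face selectivity between a methyl and a CH2 substituent under kinetic control: the thermodynamic preference for the (2E)-enone (long chain anti to the aroyl group) gives the catalyst one dominant geometry to read, the silylated C5 oxygen leaves a single phenol for the basic site, and the electron-rich para-silyloxy aryloxide is a poor leaving group, which slows racemisation by retro-oxa-Michael opening.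

**Step 5**
Reactants: 8 (2R)-chromanone from step 4
Product: 9 (2R)-2-[(3E)-4,8-dimethylnona-3,7-dien-1-yl]-2,8-dimethyl-6-[(triisopropylsilyl)oxy]chroman-4-ol (mixture of C4 epimers)
Conditions: NaBH4, MeOH/THF, 0 °C
Reagents that add atoms: none
Why: Hydride 1,2-reduction of the aryl ketone (NaBH4 reduction) removes the carbonyl that makes retro-oxa-Michael ring opening possible, so C2 is fixed from here on; the new C4 centre forms unselectively and is erased in step 6.

**Step 6**
Reactants: 9 (2R)-chroman-4-ol
Product: 10 triisopropyl({(2R)-2-[(3E)-4,8-dimethylnona-3,7-dien-1-yl]-2,8-dimethyl-2H-chromen-6-yl}oxy)silane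
Conditions: Burgess reagent (1.5 equiv), benzene, 50 °C, exclusion of light
Reagents that add atoms: none
Why: Burgess dehydration proceeds by syn-elimination of the benzylic sulfamate ester under neutral conditions, which should give the conjugated 2H-chromene without the acid that could cyclise the polyene chain or dimerise the electron-rich chromene.

**Step 7**
Reactants: 10 (2R)-2H-chromene
Product: 11 triisopropyl({(2R)-2-[(3E)-4,8-dimethylnona-3,7-dien-1-yl]-2,8-dimethylchroman-6-yl}oxy)silane
Conditions: 2-nitrobenzenesulfonylhydrazide (NBSH, added in portions), Et3N, CH2Cl2, rt, exclusion of light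
Reagents that add atoms: none
Why: Diimide generated from NBSH transfers H2 in a concerted syn fashion and discriminates by degree of substitution, so the cis-disubstituted C3=C4 ring olefin should be reduced ahead of the two trisubstituted chain olefins (chemoselective diimide reduction), and C2 is not involved.

**Step 8**
Reactants: 11 (2R)-chroman silyl ether
Product: 13 (2E,6E)-9-{(2R)-2,8-dimethyl-6-[(triisopropylsilyl)oxy]chroman-2-yl}-2,6-dimethylnona-2,6-dienal, via terminal allylic alcohol 12 (not isolated)
Conditions: SeO2 (0.3 equiv), t-BuOOH (3 equiv), salicylic acid (0.1 equiv), CH2Cl2, 0 °C → rt; crude, MnO2, CH2Cl2, rt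
Reagents that add atoms: selenium dioxide, O=[Se]=O; tert-butyl hydroperoxide, CC(C)(C)OO
Why: The Sharpless SeO2/t-BuOOH allylic oxidation (ene reaction then [2,3]-sigmatropic shift) attacks the (E)-methyl group of the most accessible, terminal isopropylidene unit, and MnO2 then converges the alcohol/aldehyde mixture on the (E)-enal by allylic alcohol oxidation.

**Step 9**
Reactants: 13 (2E,6E)-dienal
Product: 14 (2E,6E)-9-{(2R)-2,8-dimethyl-6-[(triisopropylsilyl)oxy]chroman-2-yl}-2,6-dimethylnona-2,6-dienoic acid
Conditions: NaClO2, NaH2PO4, 2-methyl-2-butene (excess), t-BuOH/H2O, 0 °C → rt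
Reagents that add atoms: sodium chlorite, [Na+].[O-]Cl=O
Why: Pinnick oxidation converts the enal into the acid with retention of the (E)-geometry, 2-methyl-2-butene scavenging hypochlorous acid so that the silylated electron-rich arene and the remaining olefin are spared.

**Step 10**
Reactants: 14 silyl-protected dienoic acid
Product: 15 (2E,6E)-9-[(2R)-6-hydroxy-2,8-dimethylchroman-2-yl]-2,6-dimethylnona-2,6-dienoic acid (target)
Conditions: TBAF (1.5 equiv), AcOH (1.5 equiv), THF, 0 °C → rt
Reagents that add atoms: none
Why: Fluoride cleaves the aryl silyl ether (desilylation), and buffering with acetic acid keeps the liberated electron-rich phenol from standing as its air-sensitive phenoxide.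

**Compound list**

1 | 4-methoxy-2-methylphenol | COc1ccc(O)c(C)c1 | starting material
2 | 4-methoxy-2-methylphenyl acetate | COc1ccc(OC(C)=O)c(C)c1 | intermediate (not isolated)
3 | 1-(2-hydroxy-5-methoxy-3-methylphenyl)ethanone | COc1cc(C)c(O)c(C(C)=O)c1 | intermediate
4 | 1-(2,5-dihydroxy-3-methylphenyl)ethanone | CC(=O)c1cc(O)cc(C)c1O | intermediate
5 | 1-{2-hydroxy-3-methyl-5-[(triisopropylsilyl)oxy]phenyl}ethanone | CC(=O)c1cc(O[Si](C(C)C)(C(C)C)C(C)C)cc(C)c1O | intermediate
6 | (5E)-6,10-dimethylundeca-5,9-dien-2-one (geranylacetone) | CC(=O)CC/C=C(\C)CCC=C(C)C | starting material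
7 | (2E,6E)-1-{2-hydroxy-3-methyl-5-[(triisopropylsilyl)oxy]phenyl}-3,7,11-trimethyldodeca-2,6,10-trien-1-one | C/C(=C\C(=O)c1cc(O[Si](C(C)C)(C(C)C)C(C)C)cc(C)c1O)CC/C=C(\C)CCC=C(C)C | intermediate (not isolated)
8 | (2R)-2-[(3E)-4,8-dimethylnona-3,7-dien-1-yl]-2,8-dimethyl-6-[(triisopropylsilyl)oxy]-2,3-dihydro-4H-chromen-4-one | C/C(=C\CC[C@]1(C)CC(=O)c2cc(O[Si](C(C)C)(C(C)C)C(C)C)cc(C)c2O1)CCC=C(C)C | intermediate
9 | (2R)-2-[(3E)-4,8-dimethylnona-3,7-dien-1-yl]-2,8-dimethyl-6-[(triisopropylsilyl)oxy]chroman-4-ol, C4 epimers | C/C(=C\CC[C@]1(C)CC(O)c2cc(O[Si](C(C)C)(C(C)C)C(C)C)cc(C)c2O1)CCC=C(C)C | intermediate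
10 | triisopropyl({(2R)-2-[(3E)-4,8-dimethylnona-3,7-dien-1-yl]-2,8-dimethyl-2H-chromen-6-yl}oxy)silane | C/C(=C\CC[C@]1(C)C=Cc2cc(O[Si](C(C)C)(C(C)C)C(C)C)cc(C)c2O1)CCC=C(C)C | intermediate
11 | triisopropyl({(2R)-2-[(3E)-4,8-dimethylnona-3,7-dien-1-yl]-2,8-dimethylchroman-6-yl}oxy)silane | C/C(=C\CC[C@]1(C)CCc2cc(O[Si](C(C)C)(C(C)C)C(C)C)cc(C)c2O1)CCC=C(C)C | intermediate
12 | (2E,6E)-9-{(2R)-2,8-dimethyl-6-[(triisopropylsilyl)oxy]chroman-2-yl}-2,6-dimethylnona-2,6-dien-1-ol | C/C(=C\CC[C@]1(C)CCc2cc(O[Si](C(C)C)(C(C)C)C(C)C)cc(C)c2O1)CC/C=C(\C)CO | intermediate (not isolated)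
13 | (2E,6E)-9-{(2R)-2,8-dimethyl-6-[(triisopropylsilyl)oxy]chroman-2-yl}-2,6-dimethylnona-2,6-dienal | C/C(=C\CC[C@]1(C)CCc2cc(O[Si](C(C)C)(C(C)C)C(C)C)cc(C)c2O1)CC/C=C(\C)C=O | intermediate
14 | (2E,6E)-9-{(2R)-2,8-dimethyl-6-[(triisopropylsilyl)oxy]chroman-2-yl}-2,6-dimethylnona-2,6-dienoic acid | C/C(=C\CC[C@]1(C)CCc2cc(O[Si](C(C)C)(C(C)C)C(C)C)cc(C)c2O1)CC/C=C(\C)C(=O)O | intermediate
15 | (2E,6E)-9-[(2R)-6-hydroxy-2,8-dimethylchroman-2-yl]-2,6-dimethylnona-2,6-dienoic acid | C/C(=C\CC[C@]1(C)CCc2cc(O)cc(C)c2O1)CC/C=C(\C)C(=O)O | target

Total step count: 10. Longest linear sequence: 10 steps (1 → 15); geranylacetone 6 is bought and enters at step 4.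

**Steps most likely to fail**

1. Step 4 (proposed new method). The catalyst may not discriminate well enough between the methyl and the CH2 substituent in the ring closure. Enantiopurity may also erode by reversible ring opening while the amine is present, and the ketone–ketone condensation may be slow with a hindered chiral amine. The fallback uses known chemistry and sets out from 5 and 6. The classical Kabbe condensation (pyrrolidine, toluene, rt → reflux, water removed) should give the racemic chromanone F1. Its enantiomers are separated by preparative chromatography on a chiral stationary phase (cellulose tris(3,5-dimethylphenylcarbamate)), which returns to the route at 8. The unwanted (2S)-chromanone F2 is racemised by brief re-exposure to pyrrolidine (ring opening and re-closure) and separated again.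

2. Step 7. Diimide may over-reduce the trisubstituted chain olefins, giving di- and tetrahydro by-products that are hard to remove, and the 2H-chromene may lose configurational purity by light-induced electrocyclic ring opening. The fallback sets out from 9 and bypasses the chromene altogether by Barton–McCombie deoxygenation. Treatment with 1,1′-thiocarbonyldiimidazole (DMAP cat., CH2Cl2, rt) should give the O-chroman-4-yl imidazole-1-carbothioate F3. Radical reduction (Bu3SnH, AIBN, toluene, 80 °C) then cleaves the benzylic C–O bond, and the route is rejoined at 11.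

3. Step 8. Allylic oxidation may also occur at the internal olefin (its C5′ methylene), the enal may be over-oxidised, or conversion may stay low. The fallback sets out from 11 and builds the enal by C=C bond formation instead of C–H oxidation. Cross-metathesis of the terminal isopropylidene group with excess methacrolein (second-generation Hoveyda–Grubbs catalyst, CH2Cl2, 40 °C) should give the (E)-enal directly, rejoining the route at 13. The 1,5-relationship of the two chain olefins rules out ring-closing metathesis.

**Further compounds**

F1 | step 4 | racemic 2-[(3E)-4,8-dimethylnona-3,7-dien-1-yl]-2,8-dimethyl-6-[(triisopropylsilyl)oxy]-2,3-dihydro-4H-chromen-4-one | C/C(=C\CCC1(C)CC(=O)c2cc(O[Si](C(C)C)(C(C)C)C(C)C)cc(C)c2O1)CCC=C(C)C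
F2 | step 4 | (2S)-2-[(3E)-4,8-dimethylnona-3,7-dien-1-yl]-2,8-dimethyl-6-[(triisopropylsilyl)oxy]-2,3-dihydro-4H-chromen-4-one | C/C(=C\CC[C@@]1(C)CC(=O)c2cc(O[Si](C(C)C)(C(C)C)C(C)C)cc(C)c2O1)CCC=C(C)C
F3 | step 7 | O-{(2R)-2-[(3E)-4,8-dimethylnona-3,7-dien-1-yl]-2,8-dimethyl-6-[(triisopropylsilyl)oxy]chroman-4-yl} 1H-imidazole-1-carbothioate | C/C(=C\CC[C@]1(C)CC(OC(=S)n3ccnc3)c2cc(O[Si](C(C)C)(C(C)C)C(C)C)cc(C)c2O1)CCC=C(C)C
F0 | step 8 | none | none
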